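The route rests on one disconnection of the 2,3-dihydrobenzofuran: the O1–C7a ring bond and the C7–OH bond are made together. The benzo ring carries oxygen on the neighbouring carbons C7a and C7, and O1 is tied to C3a through C2–C3. An aryne across C7–C7a can therefore take the tethered C2 alkoxide at C7a and hand the resulting C7 carbanion to an oxidant. The precursor is an open-chain, syn-aldol-derived 1,2-diarylpropane-1,3-diol monosilyl ether whose bromoarene bears iodine and a 4-chlorobenzenesulfonate on the carbons that become C7 and C7a. The bromophenol product is homologated and used to alkylate an (S)-β-arylmethyl butyrolactone.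

Key step: step 10

Remark on numbering: benzofuran locants (O1, C2, C3, C3a, C4–C7, C7a) are used for the corresponding atoms also before the ring exists.
Remark on the chemistry: all phenols and the primary alcohol are carried as triisopropylsilyl ethers. A smaller silyl group on the primary oxygen could hop to the neighbouring alkoxide in step 10 and free an oxygen able to close the isomeric five-membered ring. One fluoride treatment at the end also avoids hydrogenolysis beside the benzylic C2–O1 bond.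
Assumption: compounds 1, 6, 9 and 28 are bought.

Step 1
Reactants: 1 methyl 2-(2-hydroxyphenyl)acetate
Product: 2 methyl 2-(5-bromo-2-hydroxyphenyl)acetate
Conditions: NBS (1.0 equiv), MeCN, 0 °C → rt
Reagents that add atoms: N-bromosuccinimide, O=C1CCC(=O)N1Br
Why: Electrophilic aromatic bromination of the phenol goes to the unhindered position para to the hydroxyl (the future C5), the ester side chain being a spectator.

Step 2
Reactants: 2 methyl 2-(5-bromo-2-hydroxyphenyl)acetate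
Product: 3 methyl 2-(5-bromo-2-hydroxy-3-iodophenyl)acetate
Conditions: NIS (1.1 equiv), TsOH·H2O (10 mol %), MeCN, rt
Reagents that add atoms: N-iodosuccinimide, O=C1CCC(=O)N1I
Why: With the para position blocked, electrophilic aromatic iodination can only take the free position ortho to the hydroxyl (the future C7).

Step 3
Reactants: 3 methyl 2-(5-bromo-2-hydroxy-3-iodophenyl)acetate
Product: 4 methyl 2-{5-bromo-2-[(4-chlorophenyl)sulfonyloxy]-3-iodophenyl}acetate
Conditions: 4-ClC6H4SO2Cl, Et3N, DMAP (5 mol %), CH2Cl2, 0 °C → rt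
Reagents that add atoms: 4-chlorobenzenesulfonyl chloride, O=S(=O)(Cl)c1ccc(Cl)cc1
Why: O-Sulfonylation of the acidic dihalophenol under amine base installs the aryl sulfonate that later leaves from the future C7a.

Step 4
Reactants: 4 methyl 2-{5-bromo-2-[(4-chlorophenyl)sulfonyloxy]-3-iodophenyl}acetate
Product: 5 2-{5-bromo-2-[(4-chlorophenyl)sulfonyloxy]-3-iodophenyl}acetic acid
Conditions: 6 M aq. HCl, 1,4-dioxane, 80 °C
Reagents that add atoms: water, O
Why: Acid-catalysed ester hydrolysis frees the acid under conditions to which the aryl sulfonate and both aryl halides are inert, whereas hydroxide could attack the activated sulfonate.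

Step 5
Reactants: 5 2-{5-bromo-2-[(4-chlorophenyl)sulfonyloxy]-3-iodophenyl}acetic acid; 6 (S)-4-benzyl-1,3-oxazolidin-2-one
Product: 8 (4S)-4-benzyl-3-(2-{5-bromo-2-[(4-chlorophenyl)sulfonyloxy]-3-iodophenyl}acetyl)-1,3-oxazolidin-2-one, via mixed pivalic anhydride 7 (not isolated)
Conditions: t-BuCOCl, Et3N, THF, −20 °C; then 6, LiCl, −20 °C → rt
Reagents that add atoms: none
Why: N-Acylation of the oxazolidinone through the mixed pivalic anhydride takes place at the less hindered arylacetyl carbonyl under weakly basic conditions that spare the sulfonate.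

Step 6
Reactants: 9 vanillin (4-hydroxy-3-methoxybenzaldehyde)
Product: 10 3-methoxy-4-(triisopropylsilyloxy)benzaldehyde
Conditions: i-Pr3SiCl, imidazole, DMF, rt
Reagents that add atoms: chlorotriisopropylsilane, CC(C)[Si](Cl)(C(C)C)C(C)C
Why: Phenol silylation gives a bulky aryl silyl ether that should last through base, hydride, organometallic and peroxide steps and fall to fluoride at the end.

Step 7
Reactants: 8 (4S)-4-benzyl-3-(2-{5-bromo-2-[(4-chlorophenyl)sulfonyloxy]-3-iodophenyl}acetyl)-1,3-oxazolidin-2-one; 10 3-methoxy-4-(triisopropylsilyloxy)benzaldehyde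
Product: 13 (4S)-4-benzyl-3-[(2S,3S)-2-{5-bromo-2-[(4-chlorophenyl)sulfonyloxy]-3-iodophenyl}-3-hydroxy-3-[3-methoxy-4-(triisopropylsilyloxy)phenyl]propanoyl]-1,3-oxazolidin-2-one, via dibutylboron Z-enolate 11 (not isolated), via dibutylboron aldolate 12 (not isolated)
Conditions: Bu2BOTf, i-Pr2NEt, CH2Cl2, −78 → 0 °C; then 10, −78 → 0 °C; pH 7 phosphate buffer, MeOH, 30% H2O2, 0 °C
Reagents that add atoms: none
Why: Evans syn-aldol reaction, in which the boron Z-enolate reacts through a Zimmerman–Traxler chair on the enolate face away from the auxiliary benzyl group in the dipole-minimised rotamer, which sets both new centres as (2S,3S), the arrangement that becomes C3 (R) and C2 (S) of the dihydrobenzofuran.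

Step 8
Reactants: 13 (4S)-4-benzyl-3-[(2S,3S)-2-{5-bromo-2-[(4-chlorophenyl)sulfonyloxy]-3-iodophenyl}-3-hydroxy-3-[3-methoxy-4-(triisopropylsilyloxy)phenyl]propanoyl]-1,3-oxazolidin-2-one
Product: 14 4-bromo-2-iodo-6-{(1S,2R)-1,3-dihydroxy-1-[3-methoxy-4-(triisopropylsilyloxy)phenyl]propan-2-yl}phenyl 4-chlorobenzenesulfonate
Conditions: LiBH4, MeOH (1 equiv), THF, 0 °C
Reagents that add atoms: none
Why: Reductive cleavage of the imide by borohydride releases the primary alcohol and the auxiliary 6, does not reduce the aryl halides or the aryl sulfonate, and leaves both stereocentres untouched (the descriptor at the α-aryl carbon changes from S to R only because the priorities change).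

Step 9
Reactants: 14 4-bromo-2-iodo-6-{(1S,2R)-1,3-dihydroxy-1-[3-methoxy-4-(triisopropylsilyloxy)phenyl]propan-2-yl}phenyl 4-chlorobenzenesulfonate
Product: 15 4-bromo-2-iodo-6-{(1S,2R)-1-hydroxy-1-[3-methoxy-4-(triisopropylsilyloxy)phenyl]-3-(triisopropylsilyloxy)propan-2-yl}phenyl 4-chlorobenzenesulfonate
Conditions: i-Pr3SiCl (1.1 equiv), imidazole, DMF, 0 °C
Reagents that add atoms: chlorotriisopropylsilane, CC(C)[Si](Cl)(C(C)C)C(C)C
Why: Selective silylation, the bulky chlorosilane reacting much faster at the primary hydroxyl than at the hindered secondary benzylic one, which must stay free as the nucleophile of the next step.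

Step 10
Reactants: 15 4-bromo-2-iodo-6-{(1S,2R)-1-hydroxy-1-[3-methoxy-4-(triisopropylsilyloxy)phenyl]-3-(triisopropylsilyloxy)propan-2-yl}phenyl 4-chlorobenzenesulfonate
Product: 20 (2S,3R)-5-bromo-2-[3-methoxy-4-(triisopropylsilyloxy)phenyl]-3-[(triisopropylsilyloxy)methyl]-2,3-dihydro-1-benzofuran-7-ol, via bis-magnesiated sulfonate 16 (not isolated), via aryne magnesium alkoxide 17 (not isolated), via C7 arylmagnesium chloride 18 (not isolated), via C7 dimethyl boronate 19 (not isolated)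
Conditions: i-PrMgCl·LiCl (2.1 equiv), THF (0.02 M), −78 °C, then −78 → 20 °C; B(OMe)3, −78 → 20 °C; AcOH, 30% aq. H2O2, 0 °C
Reagents that add atoms: hydrogen peroxide, OO
Why: Proposed new method: one equivalent of i-PrMgCl deprotonates the C2 hydroxyl and the second exchanges iodine for magnesium at C7 at −78 °C; on warming, the 2-magnesiated aryl sulfonate loses chloromagnesium 4-chlorobenzenesulfonate to give the C7–C7a aryne, the tethered alkoxide adds at C7a, and the C7 arylmagnesium so formed is borylated and oxidised (1,2-shift of the aryl group from boron to oxygen) to the phenol. The closest known reaction types are aryne generation from 2-magnesiated aryl sulfonates with addition of magnesium thiolates or amides and electrophilic quench of the new aryl Grignard, the base-mediated closure of 2-(3-halophenyl)ethanols to dihydrobenzofurans through arynes, and the borate–peroxide oxidation of aryl Grignard reagents; their combination with a tethered oxygen nucleophile is untested. The dihydrofuran ring closes in a 5-exo-dig mode, O1 attacking C7a while C7 stays outside the ring. No stereocentre is formed, and C2 and C3 keep the aldol configuration because no bond to either carbon is broken, so the syn diol maps onto the trans ring. The step needs site-selective addition, which the three-atom tether enforces because C7 is out of reach; iodine-over-bromine exchange, which the faster exchange of iodine at −78 °C with one equivalent of reagent secures; and a single oxygen nucleophile, which the non-migrating triisopropylsilyl ether on the primary oxygen secures.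

Step 11
Reactants: 20 (2S,3R)-5-bromo-2-[3-methoxy-4-(triisopropylsilyloxy)phenyl]-3-[(triisopropylsilyloxy)methyl]-2,3-dihydro-1-benzofuran-7-ol
Product: 21 (2S,3R)-5-bromo-2-[3-methoxy-4-(triisopropylsilyloxy)phenyl]-7-(triisopropylsilyloxy)-3-[(triisopropylsilyloxy)methyl]-2,3-dihydro-1-benzofuran
Conditions: i-Pr3SiCl, imidazole, DMF, rt
Reagents that add atoms: chlorotriisopropylsilane, CC(C)[Si](Cl)(C(C)C)C(C)C
Why: Phenol silylation masks the acidic C7 hydroxyl before the organolithium and enolate steps.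

Step 12
Reactants: 21 (2S,3R)-5-bromo-2-[3-methoxy-4-(triisopropylsilyloxy)phenyl]-7-(triisopropylsilyloxy)-3-[(triisopropylsilyloxy)methyl]-2,3-dihydro-1-benzofuran
Product: 24 {(2S,3R)-2-[3-methoxy-4-(triisopropylsilyloxy)phenyl]-7-(triisopropylsilyloxy)-3-[(triisopropylsilyloxy)methyl]-2,3-dihydro-1-benzofuran-5-yl}methanol, via C5 aryllithium 22 (not isolated), via C5 aldehyde 23 (not isolated)
Conditions: n-BuLi, THF, −78 °C; DMF, −78 → 0 °C; then MeOH, NaBH4, 0 °C
Reagents that add atoms: N,N-dimethylformamide, CN(C)C=O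
Why: Bromine–lithium exchange, Bouveault formylation with DMF and borohydride reduction of the released aldehyde in the same flask turn the C5 bromide into a hydroxymethyl group without touching the silyl ethers or the stereocentres.

Step 13
Reactants: 24 {(2S,3R)-2-[3-methoxy-4-(triisopropylsilyloxy)phenyl]-7-(triisopropylsilyloxy)-3-[(triisopropylsilyloxy)methyl]-2,3-dihydro-1-benzofuran-5-yl}methanol
Product: 25 (2S,3R)-5-(bromomethyl)-2-[3-methoxy-4-(triisopropylsilyloxy)phenyl]-7-(triisopropylsilyloxy)-3-[(triisopropylsilyloxy)methyl]-2,3-dihydro-1-benzofuran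
Conditions: CBr4, PPh3, CH2Cl2, 0 °C
Reagents that add atoms: tetrabromomethane, BrC(Br)(Br)Br
Why: The Appel reaction converts the benzylic alcohol into the bromide under neutral conditions; the bromide is used at once.

Step 14
Reactants: 10 3-methoxy-4-(triisopropylsilyloxy)benzaldehyde
Product: 26 [3-methoxy-4-(triisopropylsilyloxy)phenyl]methanol
Conditions: NaBH4, MeOH, 0 °C
Reagents that add atoms: none
Why: Borohydride reduction of the aldehyde to the benzylic alcohol leaves the aryl silyl ether intact.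

Step 15
Reactants: 26 [3-methoxy-4-(triisopropylsilyloxy)phenyl]methanol
Product: 27 [4-(bromomethyl)-2-methoxyphenoxy]triisopropylsilane
Conditions: CBr4, PPh3, CH2Cl2, 0 °C
Reagents that add atoms: tetrabromomethane, BrC(Br)(Br)Br
Why: The Appel reaction gives the benzylic bromide under neutral conditions.

Step 16
Reactants: 28 4-tert-butoxy-4-oxobutanoic acid; 6 (S)-4-benzyl-1,3-oxazolidin-2-one
Product: 30 tert-butyl 4-[(4S)-4-benzyl-2-oxo-1,3-oxazolidin-3-yl]-4-oxobutanoate, via mixed pivalic anhydride 29 (not isolated)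
Conditions: t-BuCOCl, Et3N, THF, −20 °C; then 6, LiCl, −20 °C → rt
Reagents that add atoms: none
Why: N-Acylation of the oxazolidinone through the mixed pivalic anhydride, the tert-butyl ester being inert.

Step 17
Reactants: 30 tert-butyl 4-[(4S)-4-benzyl-2-oxo-1,3-oxazolidin-3-yl]-4-oxobutanoate; 27 [4-(bromomethyl)-2-methoxyphenoxy]triisopropylsilane
Product: 32 tert-butyl (3S)-4-[(4S)-4-benzyl-2-oxo-1,3-oxazolidin-3-yl]-3-[3-methoxy-4-(triisopropylsilyloxy)benzyl]-4-oxobutanoate, via sodium Z-enolate 31 (not isolated)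
Conditions: NaN(SiMe3)2, THF, −78 °C; then 27, −78 → −40 °C
Reagents that add atoms: none
Why: Evans asymmetric alkylation, in which the chelated sodium Z-enolate of the imide is benzylated on the face opposite the C4 benzyl group of the auxiliary, which sets the new centre as S.

Step 18
Reactants: 32 tert-butyl (3S)-4-[(4S)-4-benzyl-2-oxo-1,3-oxazolidin-3-yl]-3-[3-methoxy-4-(triisopropylsilyloxy)benzyl]-4-oxobutanoate
Product: 34 (4S)-4-[3-methoxy-4-(triisopropylsilyloxy)benzyl]dihydrofuran-2(3H)-one, via hydroxy tert-butyl ester 33 (not isolated)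
Conditions: LiBH4, MeOH (1 equiv), THF, 0 °C; aqueous work-up; then TFA, CH2Cl2, 0 °C → rt
Reagents that add atoms: none
Why: Borohydride cleaves the imide to the primary alcohol and spares the tert-butyl ester, and acid then closes the γ-lactone with loss of isobutene, the stereocentre not being involved.

Step 19
Reactants: 34 (4S)-4-[3-methoxy-4-(triisopropylsilyloxy)benzyl]dihydrofuran-2(3H)-one; 25 (2S,3R)-5-(bromomethyl)-2-[3-methoxy-4-(triisopropylsilyloxy)phenyl]-7-(triisopropylsilyloxy)-3-[(triisopropylsilyloxy)methyl]-2,3-dihydro-1-benzofuran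
Product: 36 (3S,4S)-4-[3-methoxy-4-(triisopropylsilyloxy)benzyl]-3-({(2S,3R)-2-[3-methoxy-4-(triisopropylsilyloxy)phenyl]-7-(triisopropylsilyloxy)-3-[(triisopropylsilyloxy)methyl]-2,3-dihydro-1-benzofuran-5-yl}methyl)dihydrofuran-2(3H)-one, via lithium lactone enolate 35 (not isolated)
Conditions: LiN(SiMe3)2, THF, −78 °C; then 25, DMPU, −78 → −30 °C
Reagents that add atoms: none
Why: Alkylation of the lactone lithium enolate with the benzylic bromide takes place anti to the C4 arylmethyl group and so sets C3 as S (trans-3,4-disubstituted lactone).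

Step 20
Reactants: 36 (3S,4S)-4-[3-methoxy-4-(triisopropylsilyloxy)benzyl]-3-({(2S,3R)-2-[3-methoxy-4-(triisopropylsilyloxy)phenyl]-7-(triisopropylsilyloxy)-3-[(triisopropylsilyloxy)methyl]-2,3-dihydro-1-benzofuran-5-yl}methyl)dihydrofuran-2(3H)-one
Product: 37 (3S,4S)-4-(4-hydroxy-3-methoxybenzyl)-3-{[(2S,3R)-7-hydroxy-2-(4-hydroxy-3-methoxyphenyl)-3-(hydroxymethyl)-2,3-dihydro-1-benzofuran-5-yl]methyl}dihydrofuran-2(3H)-one (CNP0118131.1)
Conditions: Bu4NF (6 equiv), AcOH (6 equiv), THF, 0 °C → rt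
Reagents that add atoms: none
Why: Fluoride cleaves the three aryl silyl ethers and the primary alkyl silyl ether in one operation, and the acetic acid buffer keeps the lactone and the para-hydroxybenzylic C2–O1 ether away from free phenoxide base.

Compound list
1 | methyl 2-(2-hydroxyphenyl)acetate | COC(=O)Cc1ccccc1O | starting material
2 | methyl 2-(5-bromo-2-hydroxyphenyl)acetate | COC(=O)Cc1cc(Br)ccc1O | intermediate
3 | methyl 2-(5-bromo-2-hydroxy-3-iodophenyl)acetate | COC(=O)Cc1cc(Br)cc(I)c1O | intermediate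
4 | methyl 2-{5-bromo-2-[(4-chlorophenyl)sulfonyloxy]-3-iodophenyl}acetate | COC(=O)Cc1cc(Br)cc(I)c1OS(=O)(=O)c1ccc(Cl)cc1 | intermediate
5 | 2-{5-bromo-2-[(4-chlorophenyl)sulfonyloxy]-3-iodophenyl}acetic acid | OC(=O)Cc1cc(Br)cc(I)c1OS(=O)(=O)c1ccc(Cl)cc1 | intermediate
6 | (S)-4-benzyl-1,3-oxazolidin-2-one | O=C1N[C@@H](Cc2ccccc2)CO1 | starting material
7 | mixed anhydride of 5 with pivalic acid | CC(C)(C)C(=O)OC(=O)Cc1cc(Br)cc(I)c1OS(=O)(=O)c1ccc(Cl)cc1 | intermediate (not isolated)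
8 | (4S)-4-benzyl-3-(2-{5-bromo-2-[(4-chlorophenyl)sulfonyloxy]-3-iodophenyl}acetyl)-1,3-oxazolidin-2-one | O=C(Cc1cc(Br)cc(I)c1OS(=O)(=O)c1ccc(Cl)cc1)N1[C@@H](Cc2ccccc2)COC1=O | intermediate
9 | vanillin | COc1cc(C=O)ccc1O | starting material
10 | 3-methoxy-4-(triisopropylsilyloxy)benzaldehyde | COc1cc(C=O)ccc1O[Si](C(C)C)(C(C)C)C(C)C | intermediate
11 | dibutylboron Z-enolate of 8 | CCCCB(CCCC)O/C(=C\c1cc(Br)cc(I)c1OS(=O)(=O)c1ccc(Cl)cc1)N1[C@@H](Cc2ccccc2)COC1=O | intermediate (not isolated)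
12 | dibutylboron aldolate (O-dibutylboryl derivative of 13) | Brc1cc(I)c(OS(=O)(=O)c2ccc(Cl)cc2)c(c1)[C@H](C(=O)N1[C@@H](Cc2ccccc2)COC1=O)[C@H](OB(CCCC)CCCC)c1ccc(O[Si](C(C)C)(C(C)C)C(C)C)c(OC)c1 | intermediate (not isolated)
13 | (4S)-4-benzyl-3-[(2S,3S)-2-{5-bromo-2-[(4-chlorophenyl)sulfonyloxy]-3-iodophenyl}-3-hydroxy-3-[3-methoxy-4-(triisopropylsilyloxy)phenyl]propanoyl]-1,3-oxazolidin-2-one | Brc1cc(I)c(OS(=O)(=O)c2ccc(Cl)cc2)c(c1)[C@H](C(=O)N1[C@@H](Cc2ccccc2)COC1=O)[C@H](O)c1ccc(O[Si](C(C)C)(C(C)C)C(C)C)c(OC)c1 | intermediate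
14 | 4-bromo-2-iodo-6-{(1S,2R)-1,3-dihydroxy-1-[3-methoxy-4-(triisopropylsilyloxy)phenyl]propan-2-yl}phenyl 4-chlorobenzenesulfonate | Brc1cc(I)c(OS(=O)(=O)c2ccc(Cl)cc2)c(c1)[C@H](CO)[C@H](O)c1ccc(O[Si](C(C)C)(C(C)C)C(C)C)c(OC)c1 | intermediate
15 | 4-bromo-2-iodo-6-{(1S,2R)-1-hydroxy-1-[3-methoxy-4-(triisopropylsilyloxy)phenyl]-3-(triisopropylsilyloxy)propan-2-yl}phenyl 4-chlorobenzenesulfonate (key-step precursor) | Brc1cc(I)c(OS(=O)(=O)c2ccc(Cl)cc2)c(c1)[C@H](CO[Si](C(C)C)(C(C)C)C(C)C)[C@H](O)c1ccc(O[Si](C(C)C)(C(C)C)C(C)C)c(OC)c1 | intermediate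
16 | C7 arylmagnesium chloride / C2 chloromagnesium alkoxide of 15 | Brc1cc([Mg]Cl)c(OS(=O)(=O)c2ccc(Cl)cc2)c(c1)[C@H](CO[Si](C(C)C)(C(C)C)C(C)C)[C@H](O[Mg]Cl)c1ccc(O[Si](C(C)C)(C(C)C)C(C)C)c(OC)c1 | intermediate (not isolated)
17 | C7–C7a aryne carrying the C2 chloromagnesium alkoxide | BrC1=CC#CC(=C1)[C@H](CO[Si](C(C)C)(C(C)C)C(C)C)[C@H](O[Mg]Cl)c1ccc(O[Si](C(C)C)(C(C)C)C(C)C)c(OC)c1 | intermediate (not isolated)
18 | {(2S,3R)-5-bromo-2-[3-methoxy-4-(triisopropylsilyloxy)phenyl]-3-[(triisopropylsilyloxy)methyl]-2,3-dihydro-1-benzofuran-7-yl}magnesium chloride | Brc1cc([Mg]Cl)c2c(c1)[C@H](CO[Si](C(C)C)(C(C)C)C(C)C)[C@@H](c1ccc(O[Si](C(C)C)(C(C)C)C(C)C)c(OC)c1)O2 | intermediate (not isolated)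
19 | dimethyl {(2S,3R)-5-bromo-2-[3-methoxy-4-(triisopropylsilyloxy)phenyl]-3-[(triisopropylsilyloxy)methyl]-2,3-dihydro-1-benzofuran-7-yl}boronate | Brc1cc(B(OC)OC)c2c(c1)[C@H](CO[Si](C(C)C)(C(C)C)C(C)C)[C@@H](c1ccc(O[Si](C(C)C)(C(C)C)C(C)C)c(OC)c1)O2 | intermediate (not isolated)
20 | (2S,3R)-5-bromo-2-[3-methoxy-4-(triisopropylsilyloxy)phenyl]-3-[(triisopropylsilyloxy)methyl]-2,3-dihydro-1-benzofuran-7-ol (key-step product, trans) | Brc1cc(O)c2c(c1)[C@H](CO[Si](C(C)C)(C(C)C)C(C)C)[C@@H](c1ccc(O[Si](C(C)C)(C(C)C)C(C)C)c(OC)c1)O2 | intermediate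
21 | (2S,3R)-5-bromo-2-[3-methoxy-4-(triisopropylsilyloxy)phenyl]-7-(triisopropylsilyloxy)-3-[(triisopropylsilyloxy)methyl]-2,3-dihydro-1-benzofuran | Brc1cc(O[Si](C(C)C)(C(C)C)C(C)C)c2c(c1)[C@H](CO[Si](C(C)C)(C(C)C)C(C)C)[C@@H](c1ccc(O[Si](C(C)C)(C(C)C)C(C)C)c(OC)c1)O2 | intermediate
22 | C5 aryllithium derived from 21 | [Li]c1cc(O[Si](C(C)C)(C(C)C)C(C)C)c2c(c1)[C@H](CO[Si](C(C)C)(C(C)C)C(C)C)[C@@H](c1ccc(O[Si](C(C)C)(C(C)C)C(C)C)c(OC)c1)O2 | intermediate (not isolated)
23 | (2S,3R)-2-[3-methoxy-4-(triisopropylsilyloxy)phenyl]-7-(triisopropylsilyloxy)-3-[(triisopropylsilyloxy)methyl]-2,3-dihydro-1-benzofuran-5-carbaldehyde | O=Cc1cc(O[Si](C(C)C)(C(C)C)C(C)C)c2c(c1)[C@H](CO[Si](C(C)C)(C(C)C)C(C)C)[C@@H](c1ccc(O[Si](C(C)C)(C(C)C)C(C)C)c(OC)c1)O2 | intermediate (not isolated)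
24 | {(2S,3R)-2-[3-methoxy-4-(triisopropylsilyloxy)phenyl]-7-(triisopropylsilyloxy)-3-[(triisopropylsilyloxy)methyl]-2,3-dihydro-1-benzofuran-5-yl}methanol | OCc1cc(O[Si](C(C)C)(C(C)C)C(C)C)c2c(c1)[C@H](CO[Si](C(C)C)(C(C)C)C(C)C)[C@@H](c1ccc(O[Si](C(C)C)(C(C)C)C(C)C)c(OC)c1)O2 | intermediate
25 | (2S,3R)-5-(bromomethyl)-2-[3-methoxy-4-(triisopropylsilyloxy)phenyl]-7-(triisopropylsilyloxy)-3-[(triisopropylsilyloxy)methyl]-2,3-dihydro-1-benzofuran | BrCc1cc(O[Si](C(C)C)(C(C)C)C(C)C)c2c(c1)[C@H](CO[Si](C(C)C)(C(C)C)C(C)C)[C@@H](c1ccc(O[Si](C(C)C)(C(C)C)C(C)C)c(OC)c1)O2 | intermediate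
26 | [3-methoxy-4-(triisopropylsilyloxy)phenyl]methanol | COc1cc(CO)ccc1O[Si](C(C)C)(C(C)C)C(C)C | intermediate
27 | [4-(bromomethyl)-2-methoxyphenoxy]triisopropylsilane | COc1cc(CBr)ccc1O[Si](C(C)C)(C(C)C)C(C)C | intermediate
28 | 4-tert-butoxy-4-oxobutanoic acid | CC(C)(C)OC(=O)CCC(=O)O | starting material
29 | mixed anhydride of 28 with pivalic acid | CC(C)(C)OC(=O)CCC(=O)OC(=O)C(C)(C)C | intermediate (not isolated)
30 | tert-butyl 4-[(4S)-4-benzyl-2-oxo-1,3-oxazolidin-3-yl]-4-oxobutanoate | CC(C)(C)OC(=O)CCC(=O)N1[C@@H](Cc2ccccc2)COC1=O | intermediate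
31 | sodium Z-enolate of 30 | CC(C)(C)OC(=O)C/C=C(\[O-])N1[C@@H](Cc2ccccc2)COC1=O.[Na+] | intermediate (not isolated)
32 | tert-butyl (3S)-4-[(4S)-4-benzyl-2-oxo-1,3-oxazolidin-3-yl]-3-[3-methoxy-4-(triisopropylsilyloxy)benzyl]-4-oxobutanoate | CC(C)(C)OC(=O)C[C@H](Cc1ccc(O[Si](C(C)C)(C(C)C)C(C)C)c(OC)c1)C(=O)N1[C@@H](Cc2ccccc2)COC1=O | intermediate
33 | tert-butyl (3S)-4-hydroxy-3-[3-methoxy-4-(triisopropylsilyloxy)benzyl]butanoate | CC(C)(C)OC(=O)C[C@H](Cc1ccc(O[Si](C(C)C)(C(C)C)C(C)C)c(OC)c1)CO | intermediate (not isolated)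
34 | (4S)-4-[3-methoxy-4-(triisopropylsilyloxy)benzyl]dihydrofuran-2(3H)-one | O=C1C[C@H](Cc2ccc(O[Si](C(C)C)(C(C)C)C(C)C)c(OC)c2)CO1 | intermediate
35 | lithium enolate of 34 | [Li+].[O-]C1=C[C@H](Cc2ccc(O[Si](C(C)C)(C(C)C)C(C)C)c(OC)c2)CO1 | intermediate (not isolated)
36 | (3S,4S)-4-[3-methoxy-4-(triisopropylsilyloxy)benzyl]-3-({(2S,3R)-2-[3-methoxy-4-(triisopropylsilyloxy)phenyl]-7-(triisopropylsilyloxy)-3-[(triisopropylsilyloxy)methyl]-2,3-dihydro-1-benzofuran-5-yl}methyl)dihydrofuran-2(3H)-one | COc1cc(C[C@@H]2COC(=O)[C@H]2Cc2cc(O[Si](C(C)C)(C(C)C)C(C)C)c3c(c2)[C@H](CO[Si](C(C)C)(C(C)C)C(C)C)[C@@H](c2ccc(O[Si](C(C)C)(C(C)C)C(C)C)c(OC)c2)O3)ccc1O[Si](C(C)C)(C(C)C)C(C)C | intermediate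
37 | (3S,4S)-4-(4-hydroxy-3-methoxybenzyl)-3-{[(2S,3R)-7-hydroxy-2-(4-hydroxy-3-methoxyphenyl)-3-(hydroxymethyl)-2,3-dihydro-1-benzofuran-5-yl]methyl}dihydrofuran-2(3H)-one | COc1cc(C[C@@H]2COC(=O)[C@H]2Cc2cc(O)c3c(c2)[C@H](CO)[C@@H](c2ccc(O)c(OC)c2)O3)ccc1O | target

Total step count: 20.
Longest linear sequence: 14 steps from 1 (steps 1–5, 7–13, 19, 20).

Steps most likely to fail

Step 10 (new method). The chloromagnesium alkoxide may add too slowly to the aryne. The aryne could then be consumed by intermolecular attack of arylmagnesium species or by hydride transfer from the carbinol C–H. The alkoxide could also attack the sulfonyl sulfur before the exchange, and the C7 arylmagnesium could be protonated before it is borylated. The fallback uses known chemistry, sets out from 15 and returns at 20: the ring is closed through the other ether bond (C2–O1) and the C7 oxygen is introduced afterwards. Aqueous KOH in MeOH/THF at 50 °C cleaves the aryl sulfonate and the aryl silyl ether, leaves the primary silyl ether and should give 4-bromo-2-[(1S,2R)-1-hydroxy-1-(4-hydroxy-3-methoxyphenyl)-3-(triisopropylsilyloxy)propan-2-yl]-6-iodophenol F1. Catalytic TsOH in CH2Cl2 ionises the para-hydroxybenzylic alcohol, and the C7a phenol closes the ring to the thermodynamically preferred trans isomer 4-{(2S,3R)-5-bromo-7-iodo-3-[(triisopropylsilyloxy)methyl]-2,3-dihydro-1-benzofuran-2-yl}-2-methoxyphenol F2. i-Pr3SiCl and imidazole give (2S,3R)-5-bromo-7-iodo-2-[3-methoxy-4-(triisopropylsilyloxy)phenyl]-3-[(triisopropylsilyloxy)methyl]-2,3-dihydro-1-benzofuran F3. Iodine–magnesium exchange with i-PrMgCl·LiCl at −40 °C, B(OMe)3 and then H2O2/AcOH should deliver 20.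

Step 19. The electron-rich benzylic bromide may ionise or eliminate before it meets the enolate, proton exchange between product and enolate may lead to double alkylation, and the coupling may stall at partial conversion. The fallback sets out from 23 and 34 and returns at 36; aldehyde 23 is isolated by quenching step 12 with aqueous NH4Cl before the borohydride is added. The lithium enolate 35 adds to 23 at −78 °C, again anti to the C4 substituent, to give (3R,4S)-3-(hydroxy{(2S,3R)-2-[3-methoxy-4-(triisopropylsilyloxy)phenyl]-7-(triisopropylsilyloxy)-3-[(triisopropylsilyloxy)methyl]-2,3-dihydro-1-benzofuran-5-yl}methyl)-4-[3-methoxy-4-(triisopropylsilyloxy)benzyl]dihydrofuran-2(3H)-one F4, of which both carbinol epimers serve. PhOC(S)Cl, DMAP and pyridine convert it into the corresponding O-phenyl thionocarbonate F5. Bu3SnH and AIBN in toluene at 80 °C (Barton–McCombie deoxygenation) then remove the benzylic oxygen and should give 36.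

Step 8. The alkoxide of 13 may undergo retro-aldol cleavage (stabilised α-aryl enolate, electron-rich aldehyde) and epimerise at the α-aryl centre before hydride reaches the imide, and the sulfonyl group may transfer to the new alkoxides. The fallback sets out from 13 and returns at 15; it replaces reduction of the free aldol by reduction of an O-capped aldol that cannot fragment. Et3SiOTf and 2,6-lutidine give (4S)-4-benzyl-3-[(2S,3S)-2-{5-bromo-2-[(4-chlorophenyl)sulfonyloxy]-3-iodophenyl}-3-[3-methoxy-4-(triisopropylsilyloxy)phenyl]-3-(triethylsilyloxy)propanoyl]-1,3-oxazolidin-2-one F6. LiBH4 then gives 4-bromo-2-iodo-6-{(1S,2R)-3-hydroxy-1-[3-methoxy-4-(triisopropylsilyloxy)phenyl]-1-(triethylsilyloxy)propan-2-yl}phenyl 4-chlorobenzenesulfonate F7. i-Pr3SiCl and imidazole give 4-bromo-2-iodo-6-{(1S,2R)-1-[3-methoxy-4-(triisopropylsilyloxy)phenyl]-1-(triethylsilyloxy)-3-(triisopropylsilyloxy)propan-2-yl}phenyl 4-chlorobenzenesulfonate F8. HF·pyridine buffered with pyridine in THF at 0 °C removes only the triethylsilyl group and should give 15.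

Further compounds
F1 | step 10 | 4-bromo-2-[(1S,2R)-1-hydroxy-1-(4-hydroxy-3-methoxyphenyl)-3-(triisopropylsilyloxy)propan-2-yl]-6-iodophenol | Brc1cc(I)c(O)c(c1)[C@H](CO[Si](C(C)C)(C(C)C)C(C)C)[C@H](O)c1ccc(O)c(OC)c1
F2 | step 10 | 4-{(2S,3R)-5-bromo-7-iodo-3-[(triisopropylsilyloxy)methyl]-2,3-dihydro-1-benzofuran-2-yl}-2-methoxyphenol | Brc1cc(I)c2c(c1)[C@H](CO[Si](C(C)C)(C(C)C)C(C)C)[C@@H](c1ccc(O)c(OC)c1)O2
F3 | step 10 | (2S,3R)-5-bromo-7-iodo-2-[3-methoxy-4-(triisopropylsilyloxy)phenyl]-3-[(triisopropylsilyloxy)methyl]-2,3-dihydro-1-benzofuran | Brc1cc(I)c2c(c1)[C@H](CO[Si](C(C)C)(C(C)C)C(C)C)[C@@H](c1ccc(O[Si](C(C)C)(C(C)C)C(C)C)c(OC)c1)O2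
F4 | step 19 | (3R,4S)-3-(hydroxy{(2S,3R)-2-[3-methoxy-4-(triisopropylsilyloxy)phenyl]-7-(triisopropylsilyloxy)-3-[(triisopropylsilyloxy)methyl]-2,3-dihydro-1-benzofuran-5-yl}methyl)-4-[3-methoxy-4-(triisopropylsilyloxy)benzyl]dihydrofuran-2(3H)-one | COc1cc(C[C@@H]2COC(=O)[C@H]2C(O)c2cc(O[Si](C(C)C)(C(C)C)C(C)C)c3c(c2)[C@H](CO[Si](C(C)C)(C(C)C)C(C)C)[C@@H](c2ccc(O[Si](C(C)C)(C(C)C)C(C)C)c(OC)c2)O3)ccc1O[Si](C(C)C)(C(C)C)C(C)C
F5 | step 19 | O-phenyl thionocarbonate of F4 | COc1cc(C[C@@H]2COC(=O)[C@H]2C(OC(=S)Oc2ccccc2)c2cc(O[Si](C(C)C)(C(C)C)C(C)C)c3c(c2)[C@H](CO[Si](C(C)C)(C(C)C)C(C)C)[C@@H](c2ccc(O[Si](C(C)C)(C(C)C)C(C)C)c(OC)c2)O3)ccc1O[Si](C(C)C)(C(C)C)C(C)C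
F6 | step 8 | (4S)-4-benzyl-3-[(2S,3S)-2-{5-bromo-2-[(4-chlorophenyl)sulfonyloxy]-3-iodophenyl}-3-[3-methoxy-4-(triisopropylsilyloxy)phenyl]-3-(triethylsilyloxy)propanoyl]-1,3-oxazolidin-2-one | Brc1cc(I)c(OS(=O)(=O)c2ccc(Cl)cc2)c(c1)[C@H](C(=O)N1[C@@H](Cc2ccccc2)COC1=O)[C@H](O[Si](CC)(CC)CC)c1ccc(O[Si](C(C)C)(C(C)C)C(C)C)c(OC)c1
F7 | step 8 | 4-bromo-2-iodo-6-{(1S,2R)-3-hydroxy-1-[3-methoxy-4-(triisopropylsilyloxy)phenyl]-1-(triethylsilyloxy)propan-2-yl}phenyl 4-chlorobenzenesulfonate | Brc1cc(I)c(OS(=O)(=O)c2ccc(Cl)cc2)c(c1)[C@H](CO)[C@H](O[Si](CC)(CC)CC)c1ccc(O[Si](C(C)C)(C(C)C)C(C)C)c(OC)c1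
F8 | step 8 | 4-bromo-2-iodo-6-{(1S,2R)-1-[3-methoxy-4-(triisopropylsilyloxy)phenyl]-1-(triethylsilyloxy)-3-(triisopropylsilyloxy)propan-2-yl}phenyl 4-chlorobenzenesulfonate | Brc1cc(I)c(OS(=O)(=O)c2ccc(Cl)cc2)c(c1)[C@H](CO[Si](C(C)C)(C(C)C)C(C)C)[C@H](O[Si](CC)(CC)CC)c1ccc(O[Si](C(C)C)(C(C)C)C(C)C)c(OC)c1
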